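**Retrosynthetic overview**
1. The target is a C2-symmetric dimer. Its cyclobutane C8–C9–C9′–C8′ (lindenane numbering) is a masked succinic acid chain: C8/C8′ are the carboxyl carbons, and each α-carbon C9/C9′ is bonded to the methyl-bearing quaternary C10/C10′ of a cyclopropane-fused five-membered ring A. The strategy rests on this feature.
2. Last disconnection: both six-membered rings B and both butenolides (C7–C8, C11–C12, C12–O on each side) open to a cyclobutane-1,2-dione with two but-2-ynyl chains, plus CO.
3. The four-membered ring (C8–C8′) goes back to a 2,3-disubstituted dimethyl succinate (acyloin), C4=C15 to the ring-A ketones, and C5–C6 to enolate propargylation.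
4. Key disconnection: C9–C10 and C9′–C10′, by twofold Mukaiyama–Michael addition of the succinate bis(silyl ketene acetal) to two molecules of (1S,5R)-4-methylbicyclo[3.1.0]hex-3-en-2-one, made from (S)-epichlorohydrin.
5. Forward ring order: cyclopropane and ring A together (step 2), cyclobutane (step 10), then both rings B and both lactones (step 12).

Key step: step 7

Remark on numbering: lindenane numbering is used. C1–C3 form the cyclopropane (C2 is its CH2); C4, C5 and C10 complete ring A; C14 is the methyl on C10; C5–C10 form ring B; C11–C13 and the ring oxygen complete the lactone; C15 is the exocyclic CH2; primes mark the second half.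
Assumption: 13 is used as the mixture of enol ether geometries that forms, and 15 and 17–21 are drawn as the C2-symmetric isomer with the C9/C9′ configuration of the target. Step 7 is not expected to control these two epimerisable centres; their epimers are carried along and corrected in step 12.

Step 1
Reactants: 1 (S)-epichlorohydrin; 2 allylmagnesium chloride
Product: 4 (S)-2-(but-3-en-1-yl)oxirane, via (S)-1-chlorohex-5-en-2-ol 3 (not isolated)
Conditions: CuI (5 mol%), THF, −40 → 0 °C; then aq NaOH, rt
Reagents that add atoms: none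
Why: Copper-catalysed Grignard opening of the epoxide at its CH2 terminus, then Williamson closure onto the CH2Cl carbon; the C–O bond at the stereocentre is never broken, so (S)-1 should give (S)-4.

Step 2
Reactants: 4 (S)-2-(but-3-en-1-yl)oxirane
Product: 5 (1S,2S,5R)-bicyclo[3.1.0]hexan-2-ol
Conditions: LTMP (2 equiv, from 2,2,6,6-tetramethylpiperidine and n-BuLi), t-BuOMe, 0 °C → rt
Reagents that add atoms: none
Why: Hodgson cyclopropanation: LTMP lithiates the terminal epoxide carbon trans to the chain and the carbenoid adds to the tethered alkene through a chair-like transition state, so the carbinol carbon keeps the epoxide configuration and fixes both bridgeheads trans to the OH.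

Step 3
Reactants: 5 (1S,2S,5R)-bicyclo[3.1.0]hexan-2-ol
Product: 6 (1S,5R)-bicyclo[3.1.0]hexan-2-one
Conditions: TEMPO (1 mol%), KBr (10 mol%), NaOCl (1.1 equiv), NaHCO3, CH2Cl2/H2O, 0 °C
Reagents that add atoms: none
Why: Anelli (oxoammonium) oxidation of a secondary alcohol under buffered conditions that leave the cyclopropane alone; only the carbinol centre is removed.

Step 4
Reactants: 6 (1S,5R)-bicyclo[3.1.0]hexan-2-one
Product: 8 (1S,5S)-bicyclo[3.1.0]hex-3-en-2-one, via lithium bicyclo[3.1.0]hex-2-en-2-olate 7 (not isolated)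
Conditions: LDA, THF, −78 °C; then N-tert-butylbenzenesulfinimidoyl chloride, −78 °C
Reagents that add atoms: none
Why: Mukaiyama dehydrogenation: the enolate (only C3 can be deprotonated, the other α-carbon being a cyclopropane bridgehead) attacks sulfur, and syn-elimination of the sulfenamide through a five-membered transition state should give the enone at low temperature.

Step 5
Reactants: 8 (1S,5S)-bicyclo[3.1.0]hex-3-en-2-one
Product: 10 (1S,5R)-4-methylbicyclo[3.1.0]hex-3-en-2-one, via lithium 4-methylbicyclo[3.1.0]hex-2-en-2-olate 9 (not isolated)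
Conditions: Me2CuLi (from MeLi and CuI), Et2O, −78 °C; then N-tert-butylbenzenesulfinimidoyl chloride, THF, −78 °C → rt
Reagents that add atoms: lithium dimethylcuprate, [Li+].C[Cu-]C
Why: Gilman conjugate addition anti to the cyclopropane CH2, then the same sulfinimidoyl dehydrogenation of the regiodefined enolate; the transient C4 stereocentre is erased when C3=C4 re-forms, leaving the β-methyl enone.

Step 6
Reactants: 11 dimethyl succinate
Product: 13 1,4-dimethoxy-1,4-bis(trimethylsilyloxy)buta-1,3-diene, via methyl 4-methoxy-4-(trimethylsilyloxy)but-3-enoate 12 (not isolated)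
Conditions: LDA (2.3 equiv), Me3SiCl (2.6 equiv, present from the start), THF, −78 °C → rt
Reagents that add atoms: chlorotrimethylsilane, C[Si](C)(C)Cl
Why: Twofold O-silylation of the ester enolates (silyl ketene acetal formation) with in situ silyl chloride quench, which should outrun Claisen self-condensation of the succinate enolate; no stereocentre is formed.

Step 7
Reactants: 10 (1S,5R)-4-methylbicyclo[3.1.0]hex-3-en-2-one (2.2 equiv); 13 1,4-dimethoxy-1,4-bis(trimethylsilyloxy)buta-1,3-diene
Product: 15 dimethyl 2,3-bis(2-methyl-4-oxobicyclo[3.1.0]hexan-2-yl)butanedioate (C2-symmetric isomer; in each bicycle the methyl is syn and the succinate carbon anti to the cyclopropane CH2), via mono-adduct titanium enolate 14 (not isolated)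
Conditions: TiCl4 (2.2 equiv), CH2Cl2, −78 °C; 13 added slowly, −78 → −40 °C; aq NaHCO3
Reagents that add atoms: none
Why: TiCl4 binds the enone carbonyl of 10, the α-carbon C9 of the ketene acetal attacks the β-carbon C10 through an open transition state and loss of Me3SiCl leaves a titanium enolate and an ester; the adduct 14 still carries the second ketene acetal at C9′, which adds in the same way to a second activated enone (C9′–C10′). The closest known reaction is the Lewis acid-mediated Mukaiyama–Michael addition of ketene silyl acetals to β,β-disubstituted cyclic enones, an established way to quaternary centres. No ring is closed: two C–C bonds join two ring-A units to the four carbons of the later cyclobutane. C10 and C10′ are set by the folded bicyclo[3.1.0]hexenone, whose cyclopropane CH2 shields one face, so C9/C9′ should enter anti to it and the methyl end syn to it; both enones are the same enantiomer, so the two quaternary centres are homochiral. C9 and C9′ are formed without reliable control and stay epimerisable (α to ester, later α to the dione) until they are settled in step 12. The step needs 1,4- over 1,2-addition and a second addition next to a crowded centre: the soft ketene acetal carbon with a hard Lewis acid at −78 °C should secure the first, excess activated enone should drive the second, and the cyclopropyl ketone should survive short low-temperature exposure to TiCl4.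

Step 8
Reactants: 15 dimethyl 2,3-bis(2-methyl-4-oxobicyclo[3.1.0]hexan-2-yl)butanedioate; 16 1-bromobut-2-yne (3 equiv)
Product: 18 dimethyl 2,3-bis[3-(but-2-yn-1-yl)-2-methyl-4-oxobicyclo[3.1.0]hexan-2-yl]butanedioate (butynyl at C5/C5′ cis to the C10 methyl and trans to C9), via bis(lithium enolate) 17 (not isolated)
Conditions: LiHMDS (2.2 equiv), THF, −78 °C; then 16, DMPU, −78 → −30 °C
Reagents that add atoms: none
Why: Kinetic enolate formation at C5/C5′ (the only enolisable ketone α-position; the hindered ester α-CH at C9 is less acidic) and SN2 propargylation anti to the bulky C10 substituent C9, on the face of the C10 methyl, should set C5/C5′ with C6 trans to C9, which is also the more stable epimer at this centre.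

Step 9
Reactants: 18 dimethyl 2,3-bis[3-(but-2-yn-1-yl)-2-methyl-4-oxobicyclo[3.1.0]hexan-2-yl]butanedioate
Product: 19 dimethyl 2,3-bis[3-(but-2-yn-1-yl)-2-methyl-4-methylidenebicyclo[3.1.0]hexan-2-yl]butanedioate
Conditions: Takai–Lombardo reagent (Zn, CH2Br2, TiCl4, pre-formed in THF), CH2Cl2, 0 °C → rt
Reagents that add atoms: dibromomethane, BrCBr
Why: Takai–Lombardo methylenation with the gem-dimetallic Zn/Ti reagent is non-basic and selective for ketones over esters, so the hindered C4 ketones should be converted without epimerising C5 or C9; no stereocentre is formed.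

Step 10
Reactants: 19 dimethyl 2,3-bis[3-(but-2-yn-1-yl)-2-methyl-4-methylidenebicyclo[3.1.0]hexan-2-yl]butanedioate
Product: 20 trans-3,4-bis[3-(but-2-yn-1-yl)-2-methyl-4-methylidenebicyclo[3.1.0]hexan-2-yl]-1,2-bis(trimethylsilyloxy)cyclobut-1-ene
Conditions: Na dispersion (4.4 equiv), Me3SiCl (5 equiv), toluene, reflux
Reagents that add atoms: chlorotrimethylsilane, C[Si](C)(C)Cl
Why: Rühlmann acyloin condensation: electron transfer from sodium couples the two ester carbonyls (C8–C8′, as in the succinate to bis(silyloxy)cyclobutene case) while the silyl chloride traps methoxide and the enediolate, so C9/C9′ should not epimerise and the isolated alkenes and alkynes should not be reduced in the aprotic medium.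

Step 11
Reactants: 20 the bis(trimethylsilyloxy)cyclobutene
Product: 21 trans-3,4-bis[3-(but-2-yn-1-yl)-2-methyl-4-methylidenebicyclo[3.1.0]hexan-2-yl]cyclobutane-1,2-dione
Conditions: Br2 (1.0 equiv), CH2Cl2, −78 °C; volatiles removed in vacuo, crude dione used at once under dry conditions
Reagents that add atoms: none
Why: Bromination of the electron-rich enediol bis(silyl ether) with loss of two Me3SiBr is the standard route to cyclobutane-1,2-diones, and one equivalent at −78 °C should be consumed by this dioxygenated alkene far faster than by the 1,1-disubstituted alkenes or the alkynes.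

Step 12
Reactants: 21 the cyclobutane-1,2-dione
Product: 23 target CNP0265879.1 (C2-symmetric bis-butenolide), via mono-butenolide cyclobutanone 22 (not isolated)
Conditions: Mo(CO)6 (2.5 equiv), DMSO (12 equiv), i-Pr2NEt (0.2 equiv), toluene, 100 °C
Reagents that add atoms: molybdenum hexacarbonyl, [Mo].[C-]#[O+].[C-]#[O+].[C-]#[O+].[C-]#[O+].[C-]#[O+].[C-]#[O+]
Why: Proposed new method: a twofold intramolecular hetero-Pauson–Khand reaction in which Mo(0) binds each C7≡C11 alkyne and the neighbouring dione carbonyl C8 (then C8′), oxidative cyclisation gives an oxamolybdacyclopentene (C7–C8, ring B by 6-exo-dig closure), CO inserts into Mo–C11 and C12–O reductive elimination closes the α-methylbutenolide; the closest known reaction is the Mo(CO)6/DMSO cyclocarbonylation of 1,7-ynals bearing a methyl-substituted alkyne to cyclohexane-fused α-methylbutenolides, and α-dicarbonyl ketones are the ketone class known to enter metal-carbonyl [2+2+1] lactone formation; the tether can deliver C7 only to the face of the four-membered ring that carries C10 (cis 6/4 fusion), which sets C8/C8′ with O trans to C10; the amine should keep C9/C9′ enolising, so closure is funnelled through the arrangement with the cyclobutane anti to the axial C14 methyl, and after the first closure C9′ should settle trans to C9 before the second.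

**Compound list**
1 | (S)-epichlorohydrin | ClC[C@@H]1CO1 | starting material
2 | allylmagnesium chloride | C=CC[Mg]Cl | starting material
3 | (S)-1-chlorohex-5-en-2-ol | C=CCC[C@H](O)CCl | intermediate (not isolated)
4 | (S)-2-(but-3-en-1-yl)oxirane | C=CCC[C@H]1CO1 | intermediate
5 | (1S,2S,5R)-bicyclo[3.1.0]hexan-2-ol | O[C@@H]1[C@H]2C[C@H]2CC1 | intermediate
6 | (1S,5R)-bicyclo[3.1.0]hexan-2-one | O=C1[C@H]2C[C@H]2CC1 | intermediate
7 | lithium bicyclo[3.1.0]hex-2-en-2-olate (enolate of 6) | [Li]OC1[C@H]2C[C@H]2CC=1 | intermediate (not isolated)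
8 | (1S,5S)-bicyclo[3.1.0]hex-3-en-2-one | O=C1[C@H]2C[C@H]2C=C1 | intermediate
9 | lithium 4-methylbicyclo[3.1.0]hex-2-en-2-olate (methyl anti to the cyclopropane CH2) | [Li]OC1[C@H]2C[C@H]2[C@H](C)C=1 | intermediate (not isolated)
10 | (1S,5R)-4-methylbicyclo[3.1.0]hex-3-en-2-one | O=C1[C@H]2C[C@H]2C(C)=C1 | intermediate (key-step precursor)
11 | dimethyl succinate | COC(=O)CCC(=O)OC | starting material
12 | methyl 4-methoxy-4-(trimethylsilyloxy)but-3-enoate | COC(=O)CC=C(OC)O[Si](C)(C)C | intermediate (not isolated)
13 | 1,4-dimethoxy-1,4-bis(trimethylsilyloxy)buta-1,3-diene (geometry mixture) | COC(O[Si](C)(C)C)=CC=C(OC)O[Si](C)(C)C | intermediate (key-step precursor)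
14 | mono-adduct: trichlorotitanium enolate of one ring A, methyl ester at C8, silyl ketene acetal at C9′ | Cl[Ti](Cl)(Cl)OC1[C@H]2C[C@H]2[C@@](C)(C=1)[C@@H](C(=O)OC)C=C(OC)O[Si](C)(C)C | intermediate (not isolated)
15 | dimethyl 2,3-bis(2-methyl-4-oxobicyclo[3.1.0]hexan-2-yl)butanedioate, C2-symmetric isomer | O=C1[C@H]2C[C@H]2[C@@](C)(C1)[C@@H](C(=O)OC)[C@H](C(=O)OC)[C@@]1(C)[C@@H]2C[C@@H]2C(=O)C1 | intermediate (key-step product)
16 | 1-bromobut-2-yne | CC#CCBr | starting material
17 | bis(lithium enolate) of 15 (C4–O–Li, C4=C5 on both rings) | [Li]OC1[C@H]2C[C@H]2[C@@](C)(C=1)[C@@H](C(=O)OC)[C@H](C(=O)OC)[C@@]1(C)[C@@H]2C[C@@H]2C(O[Li])=C1 | intermediate (not isolated)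
18 | dimethyl 2,3-bis[3-(but-2-yn-1-yl)-2-methyl-4-oxobicyclo[3.1.0]hexan-2-yl]butanedioate | O=C1[C@H]2C[C@H]2[C@@](C)([C@H]1CC#CC)[C@@H](C(=O)OC)[C@H](C(=O)OC)[C@@]1(C)[C@@H]2C[C@@H]2C(=O)[C@@H]1CC#CC | intermediate
19 | dimethyl 2,3-bis[3-(but-2-yn-1-yl)-2-methyl-4-methylidenebicyclo[3.1.0]hexan-2-yl]butanedioate | C=C1[C@H]2C[C@H]2[C@@](C)([C@H]1CC#CC)[C@@H](C(=O)OC)[C@H](C(=O)OC)[C@@]1(C)[C@@H]2C[C@@H]2C(=C)[C@@H]1CC#CC | intermediate
20 | trans-3,4-bis[3-(but-2-yn-1-yl)-2-methyl-4-methylidenebicyclo[3.1.0]hexan-2-yl]-1,2-bis(trimethylsilyloxy)cyclobut-1-ene | C=C1[C@H]2C[C@H]2[C@@](C)([C@H]1CC#CC)[C@H]3C(O[Si](C)(C)C)=C(O[Si](C)(C)C)[C@@H]3[C@@]1(C)[C@@H]2C[C@@H]2C(=C)[C@@H]1CC#CC | intermediate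
21 | trans-3,4-bis[3-(but-2-yn-1-yl)-2-methyl-4-methylidenebicyclo[3.1.0]hexan-2-yl]cyclobutane-1,2-dione | C=C1[C@H]2C[C@H]2[C@@](C)([C@H]1CC#CC)[C@H]3C(=O)C(=O)[C@@H]3[C@@]1(C)[C@@H]2C[C@@H]2C(=C)[C@@H]1CC#CC | intermediate
22 | mono-annulated ketone: one ring B and butenolide closed, C8′ still a cyclobutanone carbonyl, second butynyl chain intact | C=C1[C@H]2C[C@H]2[C@@]2(C)[C@H]1CC1=C(C)C(=O)O[C@]13[C@H]2[C@@H]([C@@]2(C)[C@@H]4C[C@@H]4C(=C)[C@@H]2CC#CC)C3=O | intermediate (not isolated)
23 | CNP0265879.1 | C=C1[C@H]2C[C@H]2[C@@]2(C)[C@H]1CC1=C(C)C(=O)O[C@]13[C@H]2[C@H]1[C@@]2(C)[C@@H]4C[C@@H]4C(=C)[C@@H]2CC2=C(C)C(=O)O[C@@]213 | target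

**Step count**
Total: 12 steps. Longest linear sequence: 11 steps (steps 1–5 and 7–12, from 1 to 23); step 6 prepares the second partner.

**Steps most likely to fail**

1. Step 12 (proposed new method). The low-valent molybdenum may reduce or chelate the 1,2-dione as an enediolate instead of coupling it with the alkyne. The strained dione may decompose or ring-contract at 100 °C. Enolisation at C9/C9′ may be too slow for the facial funnelling, so that closure on the wrong face of an epimeric dione competes. Fallback with known reactions only: setting out from 15, the alkylation of step 8 is run with 1-bromo-4-(trimethylsilyl)but-2-yne F2. F2 is made from propargyltrimethylsilane by n-BuLi and paraformaldehyde, which gives 4-(trimethylsilyl)but-2-yn-1-ol F1, then CBr4/PPh3. The alkylation gives the bis(propargylsilane) diketo diester F3. Petasis methylenation (Cp2TiMe2, toluene, 70 °C) gives the bis(methylidene) diester F4, the acyloin closure of step 10 gives the bis(silyloxy)cyclobutene F5, and bromine as in step 11 gives the cyclobutane-1,2-dione F6. TiCl4 at −78 °C then triggers a twofold intramolecular SE2′ addition of the propargylsilanes to the dione carbonyls (Lewis acid-promoted propargylsilane–carbonyl addition). This closes both rings B and gives the bis(α-allenyl) diol F7. Ruthenium-carbonyl-catalysed cyclocarbonylation of the two α-allenols (Ru3(CO)12, CO, Et3N, dioxane, 100 °C) puts CO on the central allene carbon and closes both α-methylbutenolides, coming back to the route at 23.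

2. Step 7. The second conjugate addition may stall at the mono-adduct because of crowding next to the new quaternary centre. The titanium enolates may add to further enone and give oligomers. The Lewis acid may open the cyclopropyl ketone. Fallback: setting out from 10, the open-chain bis(ketene acetal) is replaced by the cyclic, flatter and more nucleophilic 2,5-bis(trimethylsilyloxy)furan F8 (from succinic anhydride, Me3SiOTf, Et3N). Its C3 and C4 add in turn to two TiCl4-activated molecules of 10 and give the trans-2,3-disubstituted succinic anhydride F9, whose five-membered ring also holds the two new chains trans. Methanolysis (MeOH, DMAP) gives the half ester F10, and Me3SiCHN2 esterifies it, coming back to the route at 15.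

3. Step 10. Electron transfer to the very hindered esters may be slow. The ester ketyls may cyclise onto the pendant alkynes instead of coupling with each other. Over-reduction may compete. Fallback: setting out from 19, the esters are reduced (LiAlH4) to the 1,4-diol F11 and oxidised (Swern) to the 1,4-dialdehyde F12. SmI2-mediated intramolecular pinacol coupling closes C8–C8′ to the cyclobutane-1,2-diol F13. Twofold Swern-type oxidation (DMSO, (CF3CO)2O, Et3N) gives the dione, coming back to the route at 21.

**Further compounds**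
F1 | step 12 | 4-(trimethylsilyl)but-2-yn-1-ol | C[Si](C)(C)CC#CCO
F2 | step 12 | 1-bromo-4-(trimethylsilyl)but-2-yne | C[Si](C)(C)CC#CCBr
F3 | step 12 | dimethyl 2,3-bis{2-methyl-4-oxo-3-[4-(trimethylsilyl)but-2-yn-1-yl]bicyclo[3.1.0]hexan-2-yl}butanedioate | O=C1[C@H]2C[C@H]2[C@@](C)([C@H]1CC#CC[Si](C)(C)C)[C@@H](C(=O)OC)[C@H](C(=O)OC)[C@@]1(C)[C@@H]2C[C@@H]2C(=O)[C@@H]1CC#CC[Si](C)(C)C
F4 | step 12 | dimethyl 2,3-bis{2-methyl-4-methylidene-3-[4-(trimethylsilyl)but-2-yn-1-yl]bicyclo[3.1.0]hexan-2-yl}butanedioate | C=C1[C@H]2C[C@H]2[C@@](C)([C@H]1CC#CC[Si](C)(C)C)[C@@H](C(=O)OC)[C@H](C(=O)OC)[C@@]1(C)[C@@H]2C[C@@H]2C(=C)[C@@H]1CC#CC[Si](C)(C)C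
F5 | step 12 | 1,2-bis(trimethylsilyloxy)cyclobut-1-ene analogue of 20 with 4-(trimethylsilyl)but-2-ynyl chains | C=C1[C@H]2C[C@H]2[C@@](C)([C@H]1CC#CC[Si](C)(C)C)[C@H]3C(O[Si](C)(C)C)=C(O[Si](C)(C)C)[C@@H]3[C@@]1(C)[C@@H]2C[C@@H]2C(=C)[C@@H]1CC#CC[Si](C)(C)C
F6 | step 12 | cyclobutane-1,2-dione analogue of 21 with 4-(trimethylsilyl)but-2-ynyl chains | C=C1[C@H]2C[C@H]2[C@@](C)([C@H]1CC#CC[Si](C)(C)C)[C@H]3C(=O)C(=O)[C@@H]3[C@@]1(C)[C@@H]2C[C@@H]2C(=C)[C@@H]1CC#CC[Si](C)(C)C
F7 | step 12 | bis(α-allenyl) diol: both rings B closed, C7/C7′ carrying =C=CH2, tertiary OH at C8/C8′ (trans) | C=C1[C@H]2C[C@H]2[C@@]2(C)[C@H]1CC(=C=C)[C@]3(O)[C@H]2[C@H]1[C@@]2(C)[C@@H]4C[C@@H]4C(=C)[C@@H]2CC(=C=C)[C@@]31O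
F8 | step 7 | 2,5-bis(trimethylsilyloxy)furan | C[Si](C)(C)Oc1ccc(O[Si](C)(C)C)o1
F9 | step 7 | trans-2,3-bis(2-methyl-4-oxobicyclo[3.1.0]hexan-2-yl)succinic anhydride | O=C1[C@H]2C[C@H]2[C@@](C)(C1)[C@H]3C(=O)OC(=O)[C@@H]3[C@@]1(C)[C@@H]2C[C@@H]2C(=O)C1
F10 | step 7 | 4-methoxy-4-oxo-2,3-bis(2-methyl-4-oxobicyclo[3.1.0]hexan-2-yl)butanoic acid (half ester) | O=C1[C@H]2C[C@H]2[C@@](C)(C1)[C@@H](C(=O)O)[C@H](C(=O)OC)[C@@]1(C)[C@@H]2C[C@@H]2C(=O)C1
F11 | step 10 | 2,3-bis[3-(but-2-yn-1-yl)-2-methyl-4-methylidenebicyclo[3.1.0]hexan-2-yl]butane-1,4-diol | C=C1[C@H]2C[C@H]2[C@@](C)([C@H]1CC#CC)[C@@H](CO)[C@H](CO)[C@@]1(C)[C@@H]2C[C@@H]2C(=C)[C@@H]1CC#CC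
F12 | step 10 | 2,3-bis[3-(but-2-yn-1-yl)-2-methyl-4-methylidenebicyclo[3.1.0]hexan-2-yl]butanedial | C=C1[C@H]2C[C@H]2[C@@](C)([C@H]1CC#CC)[C@@H](C=O)[C@H](C=O)[C@@]1(C)[C@@H]2C[C@@H]2C(=C)[C@@H]1CC#CC
F13 | step 10 | trans-3,4-bis[3-(but-2-yn-1-yl)-2-methyl-4-methylidenebicyclo[3.1.0]hexan-2-yl]cyclobutane-1,2-diol (carbinol configurations left open) | C=C1[C@H]2C[C@H]2[C@@](C)([C@H]1CC#CC)[C@H]3C(O)C(O)[C@@H]3[C@@]1(C)[C@@H]2C[C@@H]2C(=C)[C@@H]1CC#CC
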